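**Assumption:** the target SMILES has no stereocentre and no defined axis, so the compound is made as the single achiral structure drawn.

## Retrosynthetic overview

1. Artopetelin C 18 ⇐ acid-free cleavage of the three methyl ethers of benzofuran 17.
2. 17 ⇐ furan O1–C2 bond (key C–O bond), closed by a phenoxide that is only unmasked when the O-prenyl group of diaryl alkyne 15 shifts to carbon; the same event sets the C7 1,1-dimethylallyl group.
3. 15 ⇐ Sonogashira union of iodoarene 14 (from 3,5-dimethoxyphenol) with chromanyl alkyne 9.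
4. 9 ⇐ chroman O–C bond: mono-demethylation of the symmetrical 2,6-diprenyl-3,5-dimethoxybenzaldehyde 5 and ring closure of the single phenol onto its prenyl neighbour, then CHO → C≡CH; 5 comes from 3,5-dimethoxybenzaldehyde by dibromination and double Stille prenylation.
5. Ring order: chroman ring (on ring B) first, furan ring (on ring A) last.

## Route

Step 1
Reactants: 1 3,5-dimethoxybenzaldehyde; 2 bromine
Product: 3 2,6-dibromo-3,5-dimethoxybenzaldehyde
Conditions: Br2 (2.2 equiv), AcOH, rt
Reagents that add atoms: bromine (BrBr)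
Why: Electrophilic aromatic bromination, in which C2 and C6 are each ortho to one methoxy group and para to the other while C4 between the two methoxy groups is shielded, so two equivalents of bromine give the 2,6-dibromide.

Step 2
Reactants: 3 2,6-dibromo-3,5-dimethoxybenzaldehyde; 4 tributyl(3-methylbut-2-en-1-yl)stannane
Product: 5 3,5-dimethoxy-2,6-bis(3-methylbut-2-en-1-yl)benzaldehyde
Conditions: 4 (2.6 equiv), Pd(PPh3)4 (10 mol%), DMF, 100 °C
Reagents that add atoms: tributyl(3-methylbut-2-en-1-yl)stannane (CCCC[Sn](CCCC)(CCCC)CC=C(C)C)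
Why: Double Stille cross-coupling, in which the ortho formyl group speeds oxidative addition into each C–Br bond and reductive elimination from the aryl(prenyl)palladium intermediate occurs at the less hindered CH2 terminus, giving the linear prenyl groups.

Step 3
Reactants: 5 3,5-dimethoxy-2,6-bis(3-methylbut-2-en-1-yl)benzaldehyde
Product: 7 7-methoxy-2,2-dimethyl-6-(3-methylbut-2-en-1-yl)chromane-5-carbaldehyde, via monophenol aldehyde 6 (not isolated)
Conditions: EtSNa (1.3 equiv), DMF, 110 °C; AcOH, evaporate; TsOH·H2O (1.6 equiv), toluene, 60 °C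
Reagents that add atoms: none
Why: SN2 O-demethylation by ethanethiolate stops after one methyl group because the phenoxide formed deactivates the second ether, and the single free phenol then adds in Markovnikov fashion to its neighbouring prenyl double bond under Brønsted acid catalysis (intramolecular hydroalkoxylation) to close the 2,2-dimethylchroman, the methoxy-flanked prenyl group having no OH to close onto.

Step 4
Reactants: 7 7-methoxy-2,2-dimethyl-6-(3-methylbut-2-en-1-yl)chromane-5-carbaldehyde; 8 dimethyl (1-diazo-2-oxopropyl)phosphonate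
Product: 9 5-ethynyl-7-methoxy-2,2-dimethyl-6-(3-methylbut-2-en-1-yl)chromane
Conditions: 8 (1.3 equiv), K2CO3 (2 equiv), MeOH, 0 °C to rt
Reagents that add atoms: dimethyl (1-diazo-2-oxopropyl)phosphonate (COP(=O)(OC)C(=[N+]=[N-])C(C)=O)
Why: Seyferth–Gilbert homologation with the Ohira–Bestmann reagent turns the non-enolisable aryl aldehyde into the terminal alkyne under mild basic conditions that leave the prenyl group and the chroman untouched.

Step 5
Reactants: 10 3,5-dimethoxyphenol; 11 N-iodosuccinimide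
Product: 12 2-iodo-3,5-dimethoxyphenol
Conditions: NIS (1.0 equiv), CH2Cl2, 0 °C
Reagents that add atoms: N-iodosuccinimide (O=C1CCC(=O)N1I)
Why: Electrophilic aromatic iodination of the strongly activated phenol goes mainly to C2, ortho to the hydroxyl and para to a methoxy group, in preference to the more crowded C4 between the two methoxy groups, and the minor 4-iodo isomer is removed by chromatography.

Step 6
Reactants: 12 2-iodo-3,5-dimethoxyphenol; 13 1-bromo-3-methylbut-2-ene
Product: 14 2-iodo-1,5-dimethoxy-3-[(3-methylbut-2-en-1-yl)oxy]benzene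
Conditions: 13 (1.2 equiv), K2CO3 (2 equiv), acetone, 55 °C
Reagents that add atoms: 1-bromo-3-methylbut-2-ene (CC(C)=CCBr)
Why: Williamson ether synthesis, in which the phenoxide formed by K2CO3 in acetone is alkylated on oxygen by the primary allylic bromide.

Step 7
Reactants: 14 2-iodo-1,5-dimethoxy-3-[(3-methylbut-2-en-1-yl)oxy]benzene; 9 5-ethynyl-7-methoxy-2,2-dimethyl-6-(3-methylbut-2-en-1-yl)chromane
Product: 15 5-{[2,4-dimethoxy-6-(3-methylbut-2-en-1-yloxy)phenyl]ethynyl}-7-methoxy-2,2-dimethyl-6-(3-methylbut-2-en-1-yl)chromane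
Conditions: PdCl2(PPh3)2 (3 mol%), CuI (5 mol%), Et3N, THF, 55 °C
Reagents that add atoms: none
Why: Sonogashira coupling of the aryl iodide with the terminal alkyne, in which the phenol oxygen is masked as its prenyl ether so no premature ring closure can occur and aryl allyl-type ethers tolerate these mild palladium/copper conditions.

Step 8
Reactants: 15 5-{[2,4-dimethoxy-6-(3-methylbut-2-en-1-yloxy)phenyl]ethynyl}-7-methoxy-2,2-dimethyl-6-(3-methylbut-2-en-1-yl)chromane
Product: 17 4,6-dimethoxy-2-[7-methoxy-2,2-dimethyl-6-(3-methylbut-2-en-1-yl)chroman-5-yl]-7-(2-methylbut-3-en-2-yl)-1-benzofuran, via Claisen phenol 16 (not isolated)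
Conditions: Cs2CO3 (30 mol%), NMP, 175 °C, sealed tube, argon
Reagents that add atoms: none
Why: Proposed new method: a Claisen-gated cycloisomerisation in which the thermal [3,3] shift of the aryl prenyl ether can only reach the free ortho carbon (the other is blocked by the alkyne), so it installs the 1,1-dimethylallyl group and unmasks exactly the phenol oxygen that lies between that group and the alkyne; Cs2CO3 converts it at once into the phenoxide, which closes the furan by 5-endo-dig attack on the alkyne carbon bearing the chromanyl ring before the ortho-(1,1-dimethylallyl)phenol can undergo abnormal Claisen or dihydrofuran side reactions; the closest known reactions are the thermal aromatic Claisen rearrangement of aryl prenyl ethers, the base-mediated cycloisomerisation of 2-alkynylphenols, and the platinum- or gold-catalysed carboalkoxylation of 2-alkynylphenyl allyl ethers, which sends the allyl group to C3 instead; no stereocentre is formed.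

Step 9
Reactants: 17 4,6-dimethoxy-2-[7-methoxy-2,2-dimethyl-6-(3-methylbut-2-en-1-yl)chroman-5-yl]-7-(2-methylbut-3-en-2-yl)-1-benzofuran
Product: 18 Artopetelin C, 2-[7-hydroxy-2,2-dimethyl-6-(3-methylbut-2-en-1-yl)chroman-5-yl]-7-(2-methylbut-3-en-2-yl)-1-benzofuran-4,6-diol
Conditions: MeMgI (15 equiv), Et2O then neat melt, 160 °C; sat. aq. NH4Cl, 0 °C
Reagents that add atoms: none
Why: Exhaustive aryl methyl ether cleavage by methylmagnesium iodide in the melt (nucleophilic dealkylation releasing ethane) is the classical acid-free method that spares ortho-allylic phenols of the cannabidiol type, so the prenyl group, the 1,1-dimethylallyl group and the chroman ring should survive while all three methyl ethers are removed.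

## Compound list

1 | 3,5-dimethoxybenzaldehyde | COc1cc(C=O)cc(OC)c1 | starting material
2 | bromine | BrBr | starting material
3 | 2,6-dibromo-3,5-dimethoxybenzaldehyde | COc1cc(OC)c(Br)c(C=O)c1Br | intermediate
4 | tributyl(3-methylbut-2-en-1-yl)stannane | CCCC[Sn](CCCC)(CCCC)CC=C(C)C | starting material
5 | 3,5-dimethoxy-2,6-bis(3-methylbut-2-en-1-yl)benzaldehyde | COc1cc(OC)c(CC=C(C)C)c(C=O)c1CC=C(C)C | intermediate
6 | 3-hydroxy-5-methoxy-2,6-bis(3-methylbut-2-en-1-yl)benzaldehyde (monophenol aldehyde, not isolated) | COc1cc(O)c(CC=C(C)C)c(C=O)c1CC=C(C)C | intermediate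
7 | 7-methoxy-2,2-dimethyl-6-(3-methylbut-2-en-1-yl)chromane-5-carbaldehyde | COc1cc2OC(C)(C)CCc2c(C=O)c1CC=C(C)C | intermediate
8 | dimethyl (1-diazo-2-oxopropyl)phosphonate | COP(=O)(OC)C(=[N+]=[N-])C(C)=O | starting material
9 | 5-ethynyl-7-methoxy-2,2-dimethyl-6-(3-methylbut-2-en-1-yl)chromane | C#Cc1c(CC=C(C)C)c(OC)cc2OC(C)(C)CCc12 | intermediate
10 | 3,5-dimethoxyphenol | COc1cc(O)cc(OC)c1 | starting material
11 | N-iodosuccinimide | O=C1CCC(=O)N1I | starting material
12 | 2-iodo-3,5-dimethoxyphenol | COc1cc(O)c(I)c(OC)c1 | intermediate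
13 | 1-bromo-3-methylbut-2-ene | CC(C)=CCBr | starting material
14 | 2-iodo-1,5-dimethoxy-3-[(3-methylbut-2-en-1-yl)oxy]benzene | COc1cc(OC)c(I)c(OCC=C(C)C)c1 | intermediate
15 | 5-{[2,4-dimethoxy-6-(3-methylbut-2-en-1-yloxy)phenyl]ethynyl}-7-methoxy-2,2-dimethyl-6-(3-methylbut-2-en-1-yl)chromane | COc1cc(OC)c(C#Cc2c(CC=C(C)C)c(OC)cc3OC(C)(C)CCc23)c(OCC=C(C)C)c1 | intermediate
16 | 3,5-dimethoxy-2-{[7-methoxy-2,2-dimethyl-6-(3-methylbut-2-en-1-yl)chroman-5-yl]ethynyl}-6-(2-methylbut-3-en-2-yl)phenol (Claisen phenol, not isolated) | C=CC(C)(C)c1c(O)c(C#Cc2c(CC=C(C)C)c(OC)cc3OC(C)(C)CCc23)c(OC)cc1OC | intermediate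
17 | 4,6-dimethoxy-2-[7-methoxy-2,2-dimethyl-6-(3-methylbut-2-en-1-yl)chroman-5-yl]-7-(2-methylbut-3-en-2-yl)-1-benzofuran | C=CC(C)(C)c1c(OC)cc(OC)c2cc(-c3c(CC=C(C)C)c(OC)cc4c3CCC(C)(C)O4)oc12 | intermediate
18 | Artopetelin C | C=CC(C)(C)c1c(O)cc(O)c2cc(-c3c(CC=C(C)C)c(O)cc4c3CCC(C)(C)O4)oc12 | target

## Step count and risks

Total steps: 9. Longest linear sequence: 7 (steps 1, 2, 3, 4, 7, 8, 9).

**Step 8 (proposed new step).** The prenyl group may migrate on to the para position, or the phenoxide may close sluggishly. The fallback uses known chemistry only and sets out from 14. Thermal aromatic Claisen rearrangement in N,N-diethylaniline at 185 °C gives 2-iodo-3,5-dimethoxy-6-(2-methylbut-3-en-2-yl)phenol F1. F1 is then joined to alkyne 9 by a one-pot Sonogashira coupling and cycloisomerisation of the resulting 2-alkynylphenol (PdCl2(PPh3)2, CuI, Et3N, DMF, 80 °C). The fallback comes back to the route at 17.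

**Step 3.** Under acid the aldehyde may close onto the second, methoxy-flanked prenyl group (carbonyl-ene or Prins reaction), or residual thiol may form a thioacetal. The fallback sets out from 6, isolated by aqueous NH4Cl work-up of the thiolate stage. The aldehyde is homologated first with 8 (K2CO3, MeOH) to 3-ethynyl-5-methoxy-2,4-bis(3-methylbut-2-en-1-yl)phenol F2. The chroman is then closed with Amberlyst 15 in CH2Cl2 at rt, where no aldehyde is present. The fallback comes back to the route at 9.

**Step 9.** The two meta-related methyl ethers on ring A may not both cleave, or the melt may damage the chroman. The fallback changes the protecting groups on ring A to MOM and sets out from alkyne 9 and purchased phloroglucinol.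
- Phloroglucinol with MOMCl (2 equiv) and i-Pr2NEt gives 3,5-bis(methoxymethoxy)phenol F3.
- NIS gives 2-iodo-3,5-bis(methoxymethoxy)phenol F4.
- Alkylation with 13 and K2CO3 gives 2-iodo-1,5-bis(methoxymethoxy)-3-[(3-methylbut-2-en-1-yl)oxy]benzene F5.
- Coupling with 9 as in step 7 gives 5-{[2,4-bis(methoxymethoxy)-6-(3-methylbut-2-en-1-yloxy)phenyl]ethynyl}-7-methoxy-2,2-dimethyl-6-(3-methylbut-2-en-1-yl)chromane F6.
- Heating as in step 8 (or the stepwise sequence given for step 8) leads through 3,5-bis(methoxymethoxy)-2-{[7-methoxy-2,2-dimethyl-6-(3-methylbut-2-en-1-yl)chroman-5-yl]ethynyl}-6-(2-methylbut-3-en-2-yl)phenol F7 to 4,6-bis(methoxymethoxy)-2-[7-methoxy-2,2-dimethyl-6-(3-methylbut-2-en-1-yl)chroman-5-yl]-7-(2-methylbut-3-en-2-yl)-1-benzofuran F8.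
- EtSNa in DMF at 120 °C removes the single remaining methyl ether on ring B, which is easy because ring A then carries no phenoxide, to give 5-[4,6-bis(methoxymethoxy)-7-(2-methylbut-3-en-2-yl)-1-benzofuran-2-yl]-2,2-dimethyl-6-(3-methylbut-2-en-1-yl)chroman-7-ol F9.
- Dilute HCl in MeOH at 40 °C cleaves the two MOM ethers.

The fallback comes back to the route at 18.

## Further compounds

F1 | step 8 | 2-iodo-3,5-dimethoxy-6-(2-methylbut-3-en-2-yl)phenol | C=CC(C)(C)c1c(O)c(I)c(OC)cc1OC
F2 | step 3 | 3-ethynyl-5-methoxy-2,4-bis(3-methylbut-2-en-1-yl)phenol | C#Cc1c(CC=C(C)C)c(O)cc(OC)c1CC=C(C)C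
F3 | step 9 | 3,5-bis(methoxymethoxy)phenol | COCOc1cc(O)cc(OCOC)c1
F4 | step 9 | 2-iodo-3,5-bis(methoxymethoxy)phenol | COCOc1cc(O)c(I)c(OCOC)c1
F5 | step 9 | 2-iodo-1,5-bis(methoxymethoxy)-3-[(3-methylbut-2-en-1-yl)oxy]benzene | COCOc1cc(OCOC)c(I)c(OCC=C(C)C)c1
F6 | step 9 | 5-{[2,4-bis(methoxymethoxy)-6-(3-methylbut-2-en-1-yloxy)phenyl]ethynyl}-7-methoxy-2,2-dimethyl-6-(3-methylbut-2-en-1-yl)chromane | COCOc1cc(OCOC)c(C#Cc2c(CC=C(C)C)c(OC)cc3OC(C)(C)CCc23)c(OCC=C(C)C)c1
F7 | step 9 | 3,5-bis(methoxymethoxy)-2-{[7-methoxy-2,2-dimethyl-6-(3-methylbut-2-en-1-yl)chroman-5-yl]ethynyl}-6-(2-methylbut-3-en-2-yl)phenol | C=CC(C)(C)c1c(O)c(C#Cc2c(CC=C(C)C)c(OC)cc3OC(C)(C)CCc23)c(OCOC)cc1OCOC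
F8 | step 9 | 4,6-bis(methoxymethoxy)-2-[7-methoxy-2,2-dimethyl-6-(3-methylbut-2-en-1-yl)chroman-5-yl]-7-(2-methylbut-3-en-2-yl)-1-benzofuran | C=CC(C)(C)c1c(OCOC)cc(OCOC)c2cc(-c3c(CC=C(C)C)c(OC)cc4c3CCC(C)(C)O4)oc12
F9 | step 9 | 5-[4,6-bis(methoxymethoxy)-7-(2-methylbut-3-en-2-yl)-1-benzofuran-2-yl]-2,2-dimethyl-6-(3-methylbut-2-en-1-yl)chroman-7-ol | C=CC(C)(C)c1c(OCOC)cc(OCOC)c2cc(-c3c(CC=C(C)C)c(O)cc4c3CCC(C)(C)O4)oc12
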